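The runs were generated by integration for an exercise, and the scatter is random.

The ratio of target to remainder, the part of the charge that is neither target nor starting material, reads 2.21 and then 1.24 in the dawn run, so the dawn flask moves towards equal shares.

all flasks: gas 19 mM (held)
- dawn: starting material 0.15 M; temperature 85 °C; run made earlier
- midnight: starting material 0.22 M; temperature 110 °C; run made earlier
- Friday's: starting material 0.30 M; temperature 130 °C; time 4.0 h
- Monday's: starting material 0.30 M; temperature 90 °C; time 4.0 h
- Thursday's: starting material 0.30 M; temperature 110 °C; time 4.0 h
- Tuesday's: starting material 0.30 M; at 90 °C until 80 min, from then on at 130 °C; time 4.0 h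

- the flask that comes out highest in amount of target, in percent of the starting material charged, or "all alike" when all lie within 1.5 percentage points (Friday's / Monday's / Thursday's / Tuesday's / all alike)
- target at the end, in percent of the starting material charged, Friday's
- target at the end, in percent of the starting material charged, Monday's
- target at the end, in percent of the starting material charged, Thursday's
- target at the end, in percent of the starting material charged, Tuesday's

- the earlier runs were read with a standard deviation of 1 percentage point
- at the start none of the gas is in solution

| run | time / h | target / % | starting material / % |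
|---|---|---|---|
| dawn | 10.0 | 66.7 | 3.1 |
| dawn | 20.0 | 60.3 | 2.4 |
| dawn | 30.0 | 56.7 | 0.7 |
| dawn | 40.0 | 56.5 | 2.7 |
| dawn | 50.0 | 55.1 | 0.4 |
| midnight | 2.50 | 53.8 | 4.8 |
| midnight | 5.00 | 49.8 | 3.2 |
| midnight | 8.00 | 51.0 | 1.1 |
| midnight | 10.0 | 51.1 | 2.4 |
| midnight | 15.0 | 52.1 | 1.7 |

(each reading ± 1 percentage point)

The useful quantity is what is left to happen: the gap, [target] minus [remainder], which in percent of the charge is 2 × target + starting material − 100%. Row by row, the dawn table gives a gap of 36.5%, then 23.0%, and in its last row 10.6%. An exponential keeping the ratio of the first two rows would reach 5.75% by the last row, and the reading stands higher than that. The dawn readings therefore show a time constant that lengthens as the gap shrinks, as in a second-order decay, where the reciprocal of the gap climbs steadily.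

Converted to concentration, the dawn gap reads 0.0548 M in the first row and 0.0159 M in the last. Read from these two rows, its reciprocal climbs at the closing rate, an apparent second-order rate constant, of 1.12 M⁻¹ h⁻¹, and the time constant at any moment is one over the closing rate times the gap.

This text's own reckoning assumes that the closing rate grows in proportion to the charge, which gives 2.23 M⁻¹ h⁻¹ for Monday's. Taking the gap at the start as equal to the charge, the reckoning gives 0.0816 M for Monday's at the end. With the starting material of the dawn run's first row, 3.1%, that means 62.0% target. Monday's is hotter than the dawn run, and the midnight run, hotter again and with another charge, reads a gap of 12.4% at 2.50 h against the dawn run's 36.5% at 10.0 h, so this figure leans high. The midnight gap reads 2.80% at 5.00 h, so Thursday's, Friday's and Tuesday's, which end at or above that run's temperature, should stand near equal shares at the end.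

The forecast, a different reckoning from plateaus and relaxation rates, gives 48.5% for Friday's, 60% for Monday's, 51.5% for Thursday's and 48.7% for Tuesday's, with Monday's highest: “Monday's is still on the overshoot”.

The flasks give 49.6% for Friday's, 57.7% for Monday's, 50.7% for Thursday's and 49.5% for Tuesday's, so Monday's comes out highest, as forecast.

    starting material + reagent ⇌ target + by-product (K = 12.0, k = 0.320 M⁻¹ s⁻¹, Ea = 77.0 kJ mol⁻¹, ΔH = −67.0 kJ mol⁻¹)
    starting material + by-product → side product (k = 0.00690 M⁻¹ s⁻¹, Ea = 65.0 kJ mol⁻¹)
    gas ⇌ reagent, rate k3*(csat - [reagent]) (kL = 0.0400 s⁻¹)
    (constants at 110 °C)

The gap turns out to be [by-product]. In Monday's it falls from 0.0918 M at 2.00 h to 0.0594 M at 4.00 h, so its reciprocal climbs at 2.97 M⁻¹ h⁻¹, which is 1.33 times the scaled closing rate. Run backwards at that rate to the neighbouring flask, Monday's stopped at 1.0 h, the line gives 0.126 M. With that flask's 10.5% starting material, the target comes to 65.8%. The neighbouring flask holds 0.128 M by-product and 66.0% target.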